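**Assumption:** the target SMILES holds no stereocentre and no stereogenic double bond (the prenyl alkene carries two identical methyl groups), so the compound is achiral and no stereocontrol is needed.

**Retrosynthetic overview**
- Target ⇐ its ring-A bis(4-methoxybenzyl) ether (final acidolysis).
- Key C–C disconnection: the bond between the ketone carbon and ring A ⇐ a diaryl ether dialdehyde. Forward, a carbene turns the ring-B aldehyde carbon into an acyl anion (Breslow intermediate), which attacks the oxygen-bearing, SNAr-electrophilic ipso carbon of ring A (Truce–Smiles O→C aryl shift); two normally electrophilic carbons are joined.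
- Diaryl ether ⇐ SNAr of atranol on a ring-A 2-fluorobenzaldehyde.
- Ring-A fluoroaldehyde ⇐ 1,3,5-trifluorobenzene by symmetry-controlled double lithiation (prenyl, then CHO) and two SNAr alkoxylations; atranol ⇐ 2,6-dimethoxy-4-methylbenzaldehyde.
- No ring is built: both benzene rings are bought, ring A elaborated first and ring B prepared in a one-step side branch.

**Route**

Step 1
Reactants: 1 1,3,5-trifluorobenzene; 2 1-bromo-3-methylbut-2-ene (prenyl bromide)
Product: 6 2,4,6-trifluoro-3-(3-methylbut-2-en-1-yl)benzaldehyde, via aryllithium 3 (not isolated), via prenylarene 4 (not isolated), via aryllithium 5 (not isolated)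
Conditions: n-BuLi (1.0 equiv), THF, −78 °C; CuBr·SMe2 (5 mol%), 2 (0.97 equiv), −78 → −30 °C; recool to −78 °C, LiN(iPr)2 (1.15 equiv); DMF (1.5 equiv), −78 → 0 °C; aq. HCl
Reagents that add atoms: N,N-dimethylformamide, CN(C)C=O
Why: Fluorine-directed ortho-lithiation, copper-catalysed SN2 allylation of the aryllithium, then a second ortho-lithiation and formylation with DMF; every ring C–H of 1 is equivalent and the two left in 4 are equivalent by symmetry, so no regiochemical question arises, and the C–H flanked by two fluorines is removed by LiN(iPr)2 at −78 °C far faster than the benzylic/allylic CH2.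

Step 2
Reactants: 6 2,4,6-trifluoro-3-(3-methylbut-2-en-1-yl)benzaldehyde
Product: 8 2-fluoro-4,6-bis[(4-methoxybenzyl)oxy]-3-(3-methylbut-2-en-1-yl)benzaldehyde, via mono-ether 7 (not isolated)
Conditions: 4-methoxybenzyl alcohol (2.1 equiv), KOtBu (2.1 equiv), DMF, −40 → 0 °C
Reagents that add atoms: 4-methoxybenzyl alcohol, COc1ccc(CO)cc1
Why: Two successive SNAr displacements of fluoride on the aldehyde-activated ring, in which (DMF, potassium counter-ion) the para-fluorine should react first and the ortho-fluorine next to H second, while the ortho-fluorine wedged between CHO and the prenyl CH2 is the most hindered and is kept for step 4.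

Step 3
Reactants: 9 2,6-dimethoxy-4-methylbenzaldehyde
Product: 10 2,6-dihydroxy-4-methylbenzaldehyde (atranol)
Conditions: BBr3 (3 equiv), CH2Cl2, −78 °C → rt; H2O
Reagents that add atoms: none
Why: Lewis-acid cleavage of aryl methyl ethers (O–B complex, then bromide SN2 at methyl), helped by chelation to the ortho carbonyl, with the aldehyde restored on aqueous work-up.

Step 4
Reactants: 8 2-fluoro-4,6-bis[(4-methoxybenzyl)oxy]-3-(3-methylbut-2-en-1-yl)benzaldehyde; 10 2,6-dihydroxy-4-methylbenzaldehyde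
Product: 11 2-{2-formyl-3,5-bis[(4-methoxybenzyl)oxy]-6-(3-methylbut-2-en-1-yl)phenoxy}-6-hydroxy-4-methylbenzaldehyde
Conditions: 10 (1.5 equiv), Cs2CO3 (2.0 equiv), DMSO, 110 °C, N2
Reagents that add atoms: none
Why: SNAr diaryl ether synthesis in which the mono-phenoxide of symmetrical atranol displaces the last fluoride, which is ortho to the activating formyl group and only meta to the two alkoxy groups; excess 10 suppresses double arylation.

Step 5
Reactants: 11 2-{2-formyl-3,5-bis[(4-methoxybenzyl)oxy]-6-(3-methylbut-2-en-1-yl)phenoxy}-6-hydroxy-4-methylbenzaldehyde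
Product: 13 2-(2,6-dihydroxy-4-methylbenzoyl)-4,6-bis[(4-methoxybenzyl)oxy]-3-(3-methylbut-2-en-1-yl)benzaldehyde, via Breslow intermediate 12 (not isolated)
Conditions: 1,3-dimethylimidazolium iodide (30 mol%), Cs2CO3 (1.5 equiv), degassed DMSO, 70 °C, Ar; cold aq. citric acid work-up
Reagents that add atoms: none
Why: Proposed new method: the carbene adds to the ring-B aldehyde to give Breslow intermediate 12, an acyl anion equivalent whose carbon attacks the oxygen-bearing ipso carbon of ring A through a five-membered spiro Meisenheimer transition state stabilised by the ortho-formyl group, after which C–O cleavage releases the ring-B phenoxide and the carbene (Truce–Smiles rearrangement, an intramolecular SNAr by an acyl anion; closest known reaction type: carbene-catalysed O-to-C aryl migration of 2-(aryloxy)benzaldehydes to 2-hydroxybenzophenones); the free ring-B phenoxide makes ring B a dead SNAr acceptor, so a Breslow intermediate formed at the ring-A aldehyde, like any seven-membered cross-benzoin adduct, can only revert, and it also deactivates the product ketone towards carbene-mediated hydride shift to a phthalide.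

Step 6
Reactants: 13 2-(2,6-dihydroxy-4-methylbenzoyl)-4,6-bis[(4-methoxybenzyl)oxy]-3-(3-methylbut-2-en-1-yl)benzaldehyde
Product: 14 2-(2,6-dihydroxy-4-methylbenzoyl)-4,6-dihydroxy-3-(3-methylbut-2-en-1-yl)benzaldehyde
Conditions: CF3CO2H (5 vol%), pentamethylbenzene (8 equiv), CH2Cl2, 0 °C, 20 min; pH 6 phosphate buffer; work up without base and away from light
Reagents that add atoms: none
Why: SN1 acidolysis of the two aryl 4-methoxybenzyl ethers with the benzyl cation trapped irreversibly by pentamethylbenzene (Friedel–Crafts alkylation), run cold, dilute and briefly so that the prenyl alkene is not protonated and no chroman forms; no stereocentre is created anywhere in the route.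

**Compound list**
1 | 1,3,5-trifluorobenzene | Fc1cc(F)cc(F)c1 | starting material
2 | 1-bromo-3-methylbut-2-ene (prenyl bromide) | CC(C)=CCBr | starting material
3 | (2,4,6-trifluorophenyl)lithium | [Li]c1c(F)cc(F)cc1F | intermediate
4 | 1,3,5-trifluoro-2-(3-methylbut-2-en-1-yl)benzene | CC(C)=CCc1c(F)cc(F)cc1F | intermediate
5 | [2,4,6-trifluoro-3-(3-methylbut-2-en-1-yl)phenyl]lithium | [Li]c1c(F)cc(F)c(CC=C(C)C)c1F | intermediate
6 | 2,4,6-trifluoro-3-(3-methylbut-2-en-1-yl)benzaldehyde | O=Cc1c(F)cc(F)c(CC=C(C)C)c1F | intermediate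
7 | 2,6-difluoro-4-[(4-methoxybenzyl)oxy]-3-(3-methylbut-2-en-1-yl)benzaldehyde | O=Cc1c(F)cc(OCc2ccc(OC)cc2)c(CC=C(C)C)c1F | intermediate
8 | 2-fluoro-4,6-bis[(4-methoxybenzyl)oxy]-3-(3-methylbut-2-en-1-yl)benzaldehyde | O=Cc1c(OCc2ccc(OC)cc2)cc(OCc2ccc(OC)cc2)c(CC=C(C)C)c1F | intermediate
9 | 2,6-dimethoxy-4-methylbenzaldehyde | COc1cc(C)cc(OC)c1C=O | starting material
10 | 2,6-dihydroxy-4-methylbenzaldehyde (atranol) | Cc1cc(O)c(C=O)c(O)c1 | intermediate
11 | 2-{2-formyl-3,5-bis[(4-methoxybenzyl)oxy]-6-(3-methylbut-2-en-1-yl)phenoxy}-6-hydroxy-4-methylbenzaldehyde | O=Cc1c(O)cc(C)cc1Oc1c(CC=C(C)C)c(OCc2ccc(OC)cc2)cc(OCc2ccc(OC)cc2)c1C=O | intermediate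
12 | Breslow intermediate: 2-{2-[(1,3-dimethyl-1,3-dihydro-2H-imidazol-2-ylidene)(hydroxy)methyl]-3-hydroxy-5-methylphenoxy}-4,6-bis[(4-methoxybenzyl)oxy]-3-(3-methylbut-2-en-1-yl)benzaldehyde | CN1C=CN(C)C1=C(O)c1c(O)cc(C)cc1Oc1c(CC=C(C)C)c(OCc2ccc(OC)cc2)cc(OCc2ccc(OC)cc2)c1C=O | intermediate
13 | 2-(2,6-dihydroxy-4-methylbenzoyl)-4,6-bis[(4-methoxybenzyl)oxy]-3-(3-methylbut-2-en-1-yl)benzaldehyde | CC(C)=CCc1c(OCc2ccc(OC)cc2)cc(OCc2ccc(OC)cc2)c(C=O)c1C(=O)c1c(O)cc(C)cc1O | intermediate
14 | 2-(2,6-dihydroxy-4-methylbenzoyl)-4,6-dihydroxy-3-(3-methylbut-2-en-1-yl)benzaldehyde | CC(C)=CCc1c(O)cc(O)c(C=O)c1C(=O)c1c(O)cc(C)cc1O | target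

**Totals**
Total step count: 6. Longest linear sequence: 5 steps (1 → 6 → 8 → 11 → 13 → 14); step 3 is a one-step side branch.

**Steps most likely to fail**

Step 5 (most likely to fail). The carbene-catalysed aryl migration has no precedent on a substrate with a second aldehyde, a hindered formyl-activated migrating ring and a free phenoxide. It may stall at the phenoxide-conjugated aldehyde, react from the wrong aldehyde, or isomerise 13 to a phthalide. The fallback sets out from 8 and comes back at 13. Aldehyde 8 is condensed with NH2OH·HCl/pyridine to (E)-2-fluoro-4,6-bis[(4-methoxybenzyl)oxy]-3-(3-methylbut-2-en-1-yl)benzaldehyde oxime F1. F1 is dehydrated (Ac2O, 90 °C) to 2-fluoro-4,6-bis[(4-methoxybenzyl)oxy]-3-(3-methylbut-2-en-1-yl)benzonitrile F2. F2 is coupled with 10 (Cs2CO3, DMSO, 90 °C; the nitrile is the stronger SNAr activator) to give 2-(2-formyl-3-hydroxy-5-methylphenoxy)-4,6-bis[(4-methoxybenzyl)oxy]-3-(3-methylbut-2-en-1-yl)benzonitrile F3. The same carbene-catalysed migration is run on F3, which now holds a single aldehyde and a carbene-inert acceptor, to give 2-(2,6-dihydroxy-4-methylbenzoyl)-4,6-bis[(4-methoxybenzyl)oxy]-3-(3-methylbut-2-en-1-yl)benzonitrile F4. The nitrile of F4 is then reduced with iBu2AlH (4 equiv, toluene, −78 °C; cold aqueous tartaric acid) to 13. The tetra-ortho-substituted ketone, held as its aluminium bis-phenoxide chelate, is expected to survive, but this is the weak point of the detour.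

Step 4. The fluoride is hindered and only moderately activated, and the atranol phenoxide is a weak nucleophile because it is conjugated and hydrogen-bonded to its aldehyde. The fallback sets out from 10 and comes back at 11. The aldehyde of 10 is masked with propane-1,3-dithiol and BF3·OEt2 (CH2Cl2, 0 °C) as 2-(1,3-dithian-2-yl)-5-methylbenzene-1,3-diol F5, whose phenoxide is an ordinary, more nucleophilic resorcinol anion. SNAr of F5 with 8 (Cs2CO3, DMSO, 100 °C) gives 2-[2-(1,3-dithian-2-yl)-3-hydroxy-5-methylphenoxy]-4,6-bis[(4-methoxybenzyl)oxy]-3-(3-methylbut-2-en-1-yl)benzaldehyde F6. Alkylative hydrolysis of the dithiane (MeI, CaCO3, MeCN/H2O, 45 °C) then gives 11.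

Step 6. Acid may cyclise the ortho-prenyl phenol to a chroman, and the product is sensitive. The fallback sets out from 6 and comes back at 14, replacing the acid-labile ethers by allyl ethers removed under neutral conditions. Double SNAr on 6 with allyl alcohol/KOtBu (DMF, −40 → 0 °C) gives 2-fluoro-3-(3-methylbut-2-en-1-yl)-4,6-bis(prop-2-en-1-yloxy)benzaldehyde F7. Coupling with 10 as in step 4 gives 2-[2-formyl-6-(3-methylbut-2-en-1-yl)-3,5-bis(prop-2-en-1-yloxy)phenoxy]-6-hydroxy-4-methylbenzaldehyde F8. The carbene-catalysed migration, run at or below 60 °C to stay under the temperature at which 2-allyloxybenzaldehydes undergo carbene-catalysed hydroacylation, gives 2-(2,6-dihydroxy-4-methylbenzoyl)-3-(3-methylbut-2-en-1-yl)-4,6-bis(prop-2-en-1-yloxy)benzaldehyde F9. Deallylation with Pd(PPh3)4 (5 mol%) and PhSO2Na (3 equiv) in THF/MeOH at rt then gives 14.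

**Further compounds**
F1 | step 5 | (E)-2-fluoro-4,6-bis[(4-methoxybenzyl)oxy]-3-(3-methylbut-2-en-1-yl)benzaldehyde oxime | O/N=C/c1c(OCc2ccc(OC)cc2)cc(OCc2ccc(OC)cc2)c(CC=C(C)C)c1F
F2 | step 5 | 2-fluoro-4,6-bis[(4-methoxybenzyl)oxy]-3-(3-methylbut-2-en-1-yl)benzonitrile | N#Cc1c(OCc2ccc(OC)cc2)cc(OCc2ccc(OC)cc2)c(CC=C(C)C)c1F
F3 | step 5 | 2-(2-formyl-3-hydroxy-5-methylphenoxy)-4,6-bis[(4-methoxybenzyl)oxy]-3-(3-methylbut-2-en-1-yl)benzonitrile | N#Cc1c(OCc2ccc(OC)cc2)cc(OCc2ccc(OC)cc2)c(CC=C(C)C)c1Oc1cc(C)cc(O)c1C=O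
F4 | step 5 | 2-(2,6-dihydroxy-4-methylbenzoyl)-4,6-bis[(4-methoxybenzyl)oxy]-3-(3-methylbut-2-en-1-yl)benzonitrile | N#Cc1c(OCc2ccc(OC)cc2)cc(OCc2ccc(OC)cc2)c(CC=C(C)C)c1C(=O)c1c(O)cc(C)cc1O
F5 | step 4 | 2-(1,3-dithian-2-yl)-5-methylbenzene-1,3-diol | Cc1cc(O)c(C2SCCCS2)c(O)c1
F6 | step 4 | 2-[2-(1,3-dithian-2-yl)-3-hydroxy-5-methylphenoxy]-4,6-bis[(4-methoxybenzyl)oxy]-3-(3-methylbut-2-en-1-yl)benzaldehyde | O=Cc1c(OCc2ccc(OC)cc2)cc(OCc2ccc(OC)cc2)c(CC=C(C)C)c1Oc1cc(C)cc(O)c1C1SCCCS1
F7 | step 6 | 2-fluoro-3-(3-methylbut-2-en-1-yl)-4,6-bis(prop-2-en-1-yloxy)benzaldehyde | O=Cc1c(OCC=C)cc(OCC=C)c(CC=C(C)C)c1F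
F8 | step 6 | 2-[2-formyl-6-(3-methylbut-2-en-1-yl)-3,5-bis(prop-2-en-1-yloxy)phenoxy]-6-hydroxy-4-methylbenzaldehyde | O=Cc1c(O)cc(C)cc1Oc1c(CC=C(C)C)c(OCC=C)cc(OCC=C)c1C=O
F9 | step 6 | 2-(2,6-dihydroxy-4-methylbenzoyl)-3-(3-methylbut-2-en-1-yl)-4,6-bis(prop-2-en-1-yloxy)benzaldehyde | CC(C)=CCc1c(OCC=C)cc(OCC=C)c(C=O)c1C(=O)c1c(O)cc(C)cc1O
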